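The teal flask was slowing.

| flask | substrate | partner | capture agent | temperature | remark | time |
|---|---|---|---|---|---|---|
| teal | 15 mM | 1.5 equiv | 4.5 mM | 25 °C | the very flask that is asked about, followed so far |  |
| violet | 15 mM | 1.5 equiv | 2.2 mM | 31 °C | run made earlier |  |
| flask | 15 mM | 1.50 equiv | 4.50 mM | 25 °C |  | 30 min |

| run | time / min | target / % |
|---|---|---|
| teal | 3.00 | 3.7 |
| teal | 8.00 | 5.9 |
| teal | 15.0 | 8.0 |
| teal | 25.0 | 8.8 |
| violet | 8.00 | 11.3 |
| violet | 15.0 | 11.8 |
| violet | 25.0 | 13.6 |
| violet | 30.0 | 12.9 |

(each reading ± 1 percentage point)

- south-west: change nothing and wait 10 min more
- south: at 30 min add partner, 50.0% of the amount charged, then wait 10 min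
- east: at 30 min take out 90% of the target then present, then wait 10 min
- north-west: at 30 min raise the temperature by 25 K, then wait 10 min

- target, in percent of the substrate first charged, at 30 min
- the option that brings most further target ("none" if no option brings more than 2 percentage points) (south-west / south / east / north-west / none)
- target present, with what was taken out counted in, in percent of the substrate first charged, after south
- target present, with what was taken out counted in, in percent of the substrate first charged, after east

- target taken out counts as made
- what was read earlier has a scatter of 1 percentage point, one standard deviation
- additions bring no volume worth counting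

In the teal flask, substrate was the limiting reagent against 1.50 equiv of partner, and target was the species I could read, so I bracketed target at 30 min. My rule was that on a curve bending downward throughout, a later stretch climbs no faster than an earlier one, and an earlier stretch no slower than a later one. My quantity was the closing gain, the rise between the last two teal readings, scaled to the further 10 min: 0.8 percentage points. The stretch before it, scaled the same way, gave 3 points, so teal had slowed, the closing gain being smaller.

If target did not fall, the last reading, 8.8%, was my bound from below. The earlier pace, carried on to 30 min, gave my bound from above, 10.3%. The closing gain, carried on the same way, gave my estimate, 9.20%, with a scatter of about 1.6 points from the two readings behind it. The closing gain also stood below the useful margin, though its own scatter was 1.4 points, so I held waiting useless on a narrow reading. The violet flask read 13.6% at 25.0 min, a lift over teal of 4.8 points, but it was warmer and held less capture agent. I could not split that lift between the two settings, so I left north-west unranked.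

The forecast, inside my bracket, gave 9.5%, chose east, put south at 12.2% and east at 15%, and called heating “an uncertain, confounded extrapolation”.

    substrate → intermediate A (k = 0.00164 /s, Ea = 85.0 kJ/mol)
    intermediate A → target (k = 0.00238 /s, Ea = 88.0 kJ/mol)
    partner + intermediate A → side product A (k = 0.0387 /M/s, Ea = 59.0 kJ/mol)
    intermediate A ⇌ intermediate B (K = 46.2, k = 0.00540 /s, Ea = 96.0 kJ/mol, ΔH = −43.0 kJ/mol)
    substrate + target → side product B (k = 0.399 /M/s, Ea = 60.0 kJ/mol)
    capture agent + intermediate B → trapped intermediate (k = 0.178 /M/s, Ea = 60.0 kJ/mol)
    (constants at 25 °C)

The teal flask gave 9.71%, inside the bracket, and the best option was north-west, which brought 17 points; south reached 10.2% and east 10.7%. At 30.0 min this flask held intermediate B at 28.7% of the substrate charged. The closing gain of 0.8 points exceeded the 0.55 points that waiting brought. The neighbouring reading of this flask at 8.0 min stood at 6.44%; the closing gain carried from there to 30 min gives an estimate of 8.20%, and the flask stood above that estimate at 9.71%.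

The data come from a simulation with made-up constants, noise included.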